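**Plan** (locants of the target's cyclohepta[b]furan-2-one core: O-1, C-2 carbonyl, C-3 methylidene carbon, C-3a, C-4 carbinol, C-5 CH2, C-6 CHCH3, C-7 tertiary carbinol, C-8 CH–OAng, C-8a)
1. Retrosynthesis: first the ketone C–C bond of the crotonoyl group (alkenylchromium + aldehyde), the angelate ester and the exocyclic methylene are removed; H-3a is traced to a butenolide, and this to an ether bridge from O-7 to C-3a; the cycloheptane is then cut at C-3a–C-4 and C-6–C-7.
2. Enabling feature: C-3a and C-7 stand 1,4 across C-8a/C-8, so C-3a, C-8a, C-8, C-7 are the four carbons of a 2,5-disubstituted furan whose oxygen survives as the 7-OH; C-4(OH)–C-5H2–C-6(CH3) is the three-carbon unit of tetrabromocyclopropene (CBr2 → C=O → CHOH; BrC=CBr → enone that takes up the methyl).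
3. Forward: furan + cyclopropene → 8-oxabicyclo[3.2.1]octadiene (seven-membered ring first, as an oxygen-bridged bicycle) → γ-lactone closed on the bicycle → bridge opened by β-elimination → trans-fused cyclohepta[b]furan-2-one → methylene, angelate, side chain.
4. Stereochemistry: 6-CH3, 4-OH, O-8a and O-8 come from exo-face attack on the bicycle (cuprate, hydride, OsO4, hydride), C-7 from the furan oxygen, H-3a from hydroxyl-directed hydrogenation; the absolute configuration comes from a CBS reduction that also separates the antipodes of the racemic cycloadduct; both side-chain alkene geometries are bought.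

Key step: step 4

Remark: tetrabromocyclopropene is not assumed to be on sale and is made in step 3. Compounds 6–11 are racemic and are drawn as the enantiomer that is carried on. In the bicycles "exo" is the face of the oxygen bridge; in the cyclohepta[b]furanones "β" is the face of H-8a.

Step 1
Reactants: 1 methyl 2-(furan-2-yl)acetate
Product: 2 methyl 2-(5-formylfuran-2-yl)acetate
Conditions: POCl3, DMF, 0 °C → rt; then aq. NaOAc
Reagents that add atoms: N,N-dimethylformamide (CN(C)C=O); water (O)
Why: Vilsmeier–Haack formylation should attack the only free α-position of the 2-alkylfuran, the most nucleophilic carbon of the ring.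

Step 2
Reactants: 2 methyl 2-(5-formylfuran-2-yl)acetate
Product: 3 methyl 2-[5-(dimethoxymethyl)furan-2-yl]acetate
Conditions: HC(OMe)3, MeOH, p-TsOH (cat.), rt; Et3N quench
Reagents that add atoms: trimethyl orthoformate (COC(OC)OC); methanol (CO)
Why: Acid-catalysed acetalisation with the orthoformate as water scavenger masks the future side-chain carbonyl carbon and removes the electron-withdrawing formyl group so that the furan can act as a diene.

Step 3
Reactants: 4 tetrachlorocyclopropene
Product: 5 tetrabromocyclopropene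
Conditions: BBr3 (excess), CH2Cl2, rt; distillation
Reagents that add atoms: boron tribromide (BrB(Br)Br)
Why: Lewis-acid halogen exchange through the aromatic trihalocyclopropenium ion should replace all four chlorines, as is known for this cyclopropene.

Step 4
Reactants: 3 methyl 2-[5-(dimethoxymethyl)furan-2-yl]acetate; 5 tetrabromocyclopropene
Product: 7 rac-methyl 2-[2,2,3,4-tetrabromo-5-(dimethoxymethyl)-8-oxabicyclo[3.2.1]octa-3,6-dien-1-yl]acetate, via Diels–Alder adduct 6 (not isolated)
Conditions: 1,4-dioxane, K2CO3 (solid), rt → 60 °C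
Reagents that add atoms: none
Why: The furan 3 is the 4π partner and the strained, electron-poor C=C of 5 the 2π partner of a concerted suprafacial Diels–Alder reaction that makes both new C–C bonds at once (each furan α-carbon to one CBr) and gives the 8-oxatricyclo[3.2.1.0(2,4)]octene 6; in 6 the gem-dibromocyclopropane ionises with disrotatory cyclopropyl-to-allyl opening of the fusion bond and bromide returns to an allyl terminus, so that the former CBr2 carbon moves into the ring and the oxabicyclo[3.2.1]octadiene 7 results. The closest known reaction type is the formal (4+3) cycloaddition of tetrahalocyclopropenes with furans (Diels–Alder reaction followed by halocyclopropane ring expansion). The seven-membered carbocycle is closed by cycloaddition (a [4+2] transition state, then one-carbon expansion of the six-membered ring) and not by a chain cyclisation, and the five-membered ether ring of the bicycle is the original furan. The only stereocentres formed are the two bridgeheads, whose cis relation is dictated by the suprafacial addition to the planar furan; 7 is racemic and the absolute configuration is fixed in step 8. The step needs periselectivity ([4+2] at the cyclopropene π bond instead of furan substitution or cyclopropene oligomerisation), which the strain and low LUMO of 5 and the electron-rich 2,5-dialkylfuran should secure, whereas exo/endo selectivity and the position of the CBr2 group do not matter because both allylic isomers give one allyl cation in step 5. The three cyclopropene carbons become C-4, C-5 and C-6 and the furan oxygen becomes the 7-hydroxyl of the target.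

Step 5
Reactants: 7 rac-methyl 2-[2,2,3,4-tetrabromo-5-(dimethoxymethyl)-8-oxabicyclo[3.2.1]octa-3,6-dien-1-yl]acetate
Product: 8 rac-methyl 2-[3,4-dibromo-5-(dimethoxymethyl)-2-oxo-8-oxabicyclo[3.2.1]octa-3,6-dien-1-yl]acetate
Conditions: AgNO3 (2.2 equiv), CaCO3, acetone–H2O, rt
Reagents that add atoms: water (O)
Why: Silver-assisted SN1 hydrolysis of the allylic gem-dibromide passes through the tribromoallyl cation, and water should attack the terminus next to the less hindered bridgehead (CH2CO2Me against the branched acetal carbon), helped by the ester carbonyl as a five-ring neighbouring group, so that the carbonyl ends up at the future C-4.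

Step 6
Reactants: 8 rac-methyl 2-[3,4-dibromo-5-(dimethoxymethyl)-2-oxo-8-oxabicyclo[3.2.1]octa-3,6-dien-1-yl]acetate
Product: 9 rac-methyl 2-[3-bromo-5-(dimethoxymethyl)-2-oxo-8-oxabicyclo[3.2.1]octa-3,6-dien-1-yl]acetate
Conditions: Zn–Ag couple, MeOH, rt, short contact time
Reagents that add atoms: none
Why: Electron-transfer reduction of a β-halo enone (a vinylogous α-halo ketone) should remove only the β-bromine, since the α-bromine cannot leave from the enone radical anion.

Step 7
Reactants: 9 rac-methyl 2-[3-bromo-5-(dimethoxymethyl)-2-oxo-8-oxabicyclo[3.2.1]octa-3,6-dien-1-yl]acetate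
Product: 11 rac-methyl 2-[5-(dimethoxymethyl)-4-exo-methyl-2-oxo-8-oxabicyclo[3.2.1]oct-6-en-1-yl]acetate, via bromo ketone 10 (not isolated)
Conditions: Me2CuLi (from MeLi, CuI), Et2O, −78 °C; NH4Cl; crude 10 then Zn–Cu couple, NH4Cl, MeOH, rt
Reagents that add atoms: methyllithium ([Li]C), used as lithium dimethylcuprate ([Li+].C[Cu-]C)
Why: Gilman cuprate 1,4-addition should deliver the methyl group from the exo face, because the endo face of the three-carbon bridge lies over the C-6=C-7 bridge, which sets the methyl-bearing centre, and zinc reduction of the α-bromo ketone then removes the last bromine.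

Step 8
Reactants: 11 rac-methyl 2-[5-(dimethoxymethyl)-4-exo-methyl-2-oxo-8-oxabicyclo[3.2.1]oct-6-en-1-yl]acetate
Product: 12 methyl 2-[(2S)-5-(dimethoxymethyl)-2-endo-hydroxy-4-exo-methyl-8-oxabicyclo[3.2.1]oct-6-en-1-yl]acetate
Conditions: (R)-2-methyl-CBS-oxazaborolidine (0.2–1 equiv), catecholborane, toluene, −78 °C; MeOH, then aqueous work-up; chromatography
Reagents that add atoms: none
Why: In this CBS reduction the oxazaborolidine should deliver hydride to the same prochiral face of either antipode of 11 (bridgehead carbon as the large group) and give the (2S)-carbinol; for the wanted antipode this is exo attack and gives the endo-alcohol 12, whereas the mirror-image ketone is turned into the exo-epimer or left behind and is removed by chromatography, which fixes the absolute configuration and uses at most half of the material.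

Step 9
Reactants: 12 methyl 2-[(2S)-5-(dimethoxymethyl)-2-endo-hydroxy-4-exo-methyl-8-oxabicyclo[3.2.1]oct-6-en-1-yl]acetate
Product: 13 methyl 2-[5-(dimethoxymethyl)-4-exo-methyl-2-endo-(triisopropylsilyloxy)-8-oxabicyclo[3.2.1]oct-6-en-1-yl]acetate
Conditions: TIPSOTf, 2,6-lutidine, CH2Cl2, −78 → 0 °C, directly after step 8
Reagents that add atoms: triisopropylsilyl trifluoromethanesulfonate (CC(C)[Si](OS(=O)(=O)C(F)(F)F)(C(C)C)C(C)C)
Why: Silyl triflate silylation of the hindered secondary alcohol blocks lactonisation onto this oxygen, and at low temperature the deactivated neopentyl-type acetal should not be touched.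

Step 10
Reactants: 13 methyl 2-[5-(dimethoxymethyl)-4-exo-methyl-2-endo-(triisopropylsilyloxy)-8-oxabicyclo[3.2.1]oct-6-en-1-yl]acetate
Product: 15 2-[5-(dimethoxymethyl)-6-exo-hydroxy-4-exo-methyl-2-endo-(triisopropylsilyloxy)-8-oxabicyclo[3.2.1]oct-1-yl]acetic acid 7-exo-lactone, via diol ester 14 (not isolated)
Conditions: OsO4 (cat.), NMO, acetone–H2O, rt; then PPTS (cat.), toluene, 60 °C
Reagents that add atoms: N-methylmorpholine N-oxide (C[N+]1([O-])CCOCC1); water (O); both oxygens are delivered through osmium tetroxide (O=[Os](=O)(=O)=O)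
Why: Upjohn dihydroxylation should occur on the exo face of the strained alkene and set both carbinol centres, and only the 7-exo hydroxyl next to the bridgehead CH2CO2Me can close a γ-lactone, which differentiates the two hydroxyls.

Step 11
Reactants: 15 2-[5-(dimethoxymethyl)-6-exo-hydroxy-4-exo-methyl-2-endo-(triisopropylsilyloxy)-8-oxabicyclo[3.2.1]oct-1-yl]acetic acid 7-exo-lactone
Product: 16 2-[5-(dimethoxymethyl)-4-exo-methyl-6-oxo-2-endo-(triisopropylsilyloxy)-8-oxabicyclo[3.2.1]oct-1-yl]acetic acid 7-exo-lactone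
Conditions: Dess–Martin periodinane, NaHCO3, CH2Cl2, 0 °C → rt
Reagents that add atoms: none
Why: Dess–Martin oxidation of the remaining secondary alcohol is mild enough for the acetal and silyl ether, and the adjacent O-bearing centre cannot epimerise because the exo-fused lactone locks it.

Step 12
Reactants: 16 2-[5-(dimethoxymethyl)-4-exo-methyl-6-oxo-2-endo-(triisopropylsilyloxy)-8-oxabicyclo[3.2.1]oct-1-yl]acetic acid 7-exo-lactone
Product: 17 2-[5-(dimethoxymethyl)-6-endo-hydroxy-4-exo-methyl-2-endo-(triisopropylsilyloxy)-8-oxabicyclo[3.2.1]oct-1-yl]acetic acid 7-exo-lactone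
Conditions: NaBH4, MeOH–CH2Cl2, −78 → −40 °C
Reagents that add atoms: none
Why: Borohydride reduction of the activated α,α'-dioxygenated ketone should take place from the exo face, since the endo face is covered by the C-3 methylene of the chair, and gives the endo alcohol (net inversion, trans to the lactone oxygen) while the lactone survives at low temperature.

Step 13
Reactants: 17 2-[5-(dimethoxymethyl)-6-endo-hydroxy-4-exo-methyl-2-endo-(triisopropylsilyloxy)-8-oxabicyclo[3.2.1]oct-1-yl]acetic acid 7-exo-lactone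
Product: 18 2-[5-(dimethoxymethyl)-4-exo-methyl-6-endo-(triethylsilyloxy)-2-endo-(triisopropylsilyloxy)-8-oxabicyclo[3.2.1]oct-1-yl]acetic acid 7-exo-lactone
Conditions: TESOTf, 2,6-lutidine, CH2Cl2, −78 °C
Reagents that add atoms: triethylsilyl trifluoromethanesulfonate (CC[Si](CC)(CC)OS(=O)(=O)C(F)(F)F)
Why: Silylation gives a temporary ether that can later be removed in the presence of the TIPS ether and keeps this hydroxyl from directing the hydrogenation of step 15.

Step 14
Reactants: 18 2-[5-(dimethoxymethyl)-4-exo-methyl-6-endo-(triethylsilyloxy)-2-endo-(triisopropylsilyloxy)-8-oxabicyclo[3.2.1]oct-1-yl]acetic acid 7-exo-lactone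
Product: 19 7β-(dimethoxymethyl)-7α-hydroxy-6α-methyl-8β-(triethylsilyloxy)-4β-(triisopropylsilyloxy)-5,6,7,8-tetrahydro-4H-cyclohepta[b]furan-2(8aH)-one
Conditions: LiHMDS (1.05 equiv), THF, −78 → −40 °C; AcOH at −78 °C; used at once
Reagents that add atoms: none
Why: In this E1cB β-elimination the lactone enolate, whose π system is aligned with the bridge C–O bond, should expel the bridging oxygen as the tertiary alkoxide (enolate to alkoxide and release of the bicycle drive it) and give the butenolide; no stereocentre is formed.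

Step 15
Reactants: 19 7β-(dimethoxymethyl)-7α-hydroxy-6α-methyl-8β-(triethylsilyloxy)-4β-(triisopropylsilyloxy)-5,6,7,8-tetrahydro-4H-cyclohepta[b]furan-2(8aH)-one
Product: 20 (3aα-H,8aβ-H)-7β-(dimethoxymethyl)-7α-hydroxy-6α-methyl-8β-(triethylsilyloxy)-4β-(triisopropylsilyloxy)octahydro-2H-cyclohepta[b]furan-2-one
Conditions: [Ir(cod)(PCy3)(py)]PF6 (10 mol %), H2 (1 atm), CH2Cl2, rt
Reagents that add atoms: none
Why: In this hydroxyl-directed homogeneous hydrogenation the tertiary 7α-OH (the oxygen that was bonded to C-3a in the bicycle) should bind iridium and deliver H2 to the α-face while the 4β-OTIPS group screens the β-face, which sets H-3a α and hence the trans ring fusion.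

Step 16
Reactants: 20 (3aα-H,8aβ-H)-7β-(dimethoxymethyl)-7α-hydroxy-6α-methyl-8β-(triethylsilyloxy)-4β-(triisopropylsilyloxy)octahydro-2H-cyclohepta[b]furan-2-one
Product: 23 (3aα-H,8aβ-H)-7β-(dimethoxymethyl)-7α-hydroxy-6α-methyl-3-methylidene-8β-(triethylsilyloxy)-4β-(triisopropylsilyloxy)octahydro-2H-cyclohepta[b]furan-2-one, via Mannich base 21 (not isolated), via methiodide 22 (not isolated)
Conditions: LDA (2.2 equiv), THF, −78 °C; CH2=NMe2+ I−, −78 → 0 °C; NH4Cl; then MeI, MeOH, rt; then aq. NaHCO3, CH2Cl2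
Reagents that add atoms: dimethylmethyleneiminium iodide, Eschenmoser's salt (C=[N+](C)C.[I-]); iodomethane (CI), which adds the N-methyl group of 22 only
Why: Mannich aminomethylation of the lactone enolate, quaternisation and Hofmann-type elimination is the standard α-methylenation of γ-lactones; the dianion has no β-leaving group and the new sp2 centre carries no stereochemistry.

Step 17
Reactants: 23 (3aα-H,8aβ-H)-7β-(dimethoxymethyl)-7α-hydroxy-6α-methyl-3-methylidene-8β-(triethylsilyloxy)-4β-(triisopropylsilyloxy)octahydro-2H-cyclohepta[b]furan-2-one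
Product: 24 (3aα-H,8aβ-H)-7β-(dimethoxymethyl)-7α,8β-dihydroxy-6α-methyl-3-methylidene-4β-(triisopropylsilyloxy)octahydro-2H-cyclohepta[b]furan-2-one
Conditions: CSA (cat.), MeOH–CH2Cl2, 0 °C
Reagents that add atoms: none
Why: Acid-catalysed methanolysis should cleave the triethylsilyl ether much faster than the triisopropylsilyl ether, and the dimethyl acetal only undergoes degenerate exchange in methanol.

Step 18
Reactants: 24 (3aα-H,8aβ-H)-7β-(dimethoxymethyl)-7α,8β-dihydroxy-6α-methyl-3-methylidene-4β-(triisopropylsilyloxy)octahydro-2H-cyclohepta[b]furan-2-one; 25 angelic acid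
Product: 26 (3aα-H,8aβ-H)-7β-(dimethoxymethyl)-7α-hydroxy-6α-methyl-3-methylidene-2-oxo-4β-(triisopropylsilyloxy)octahydro-2H-cyclohepta[b]furan-8β-yl (2Z)-2-methylbut-2-enoate
Conditions: 25, 2,4,6-trichlorobenzoyl chloride, Et3N, toluene, rt; then 24, 75 °C
Reagents that add atoms: none
Why: Yamaguchi esterification through the mixed anhydride, run without a nucleophilic catalyst, should acylate the hindered secondary alcohol with little Z-to-E isomerisation, while the tertiary hydroxyl is too hindered to react.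

Step 19
Reactants: 26 (3aα-H,8aβ-H)-7β-(dimethoxymethyl)-7α-hydroxy-6α-methyl-3-methylidene-2-oxo-4β-(triisopropylsilyloxy)octahydro-2H-cyclohepta[b]furan-8β-yl (2Z)-2-methylbut-2-enoate
Product: 27 (3aα-H,8aβ-H)-7β-formyl-7α-hydroxy-6α-methyl-3-methylidene-2-oxo-4β-(triisopropylsilyloxy)octahydro-2H-cyclohepta[b]furan-8β-yl (2Z)-2-methylbut-2-enoate
Conditions: TFA–H2O–CH2Cl2, 0 °C → rt
Reagents that add atoms: water (O)
Why: Aqueous acid hydrolysis of the dimethyl acetal frees the α-hydroxy aldehyde, and the triisopropylsilyl ether, which should survive, keeps the 4-oxygen from forming a lactol or attacking the lactone.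

Step 20
Reactants: 27 (3aα-H,8aβ-H)-7β-formyl-7α-hydroxy-6α-methyl-3-methylidene-2-oxo-4β-(triisopropylsilyloxy)octahydro-2H-cyclohepta[b]furan-8β-yl (2Z)-2-methylbut-2-enoate; 28 (E)-1-bromoprop-1-ene
Product: 29 (3aα-H,8aβ-H)-7α-hydroxy-7β-[(2E)-1-hydroxybut-2-en-1-yl]-6α-methyl-3-methylidene-2-oxo-4β-(triisopropylsilyloxy)octahydro-2H-cyclohepta[b]furan-8β-yl (2Z)-2-methylbut-2-enoate
Conditions: CrCl2 (4 equiv), NiCl2 (cat.), DMF, rt
Reagents that add atoms: none
Why: The Nozaki–Hiyama–Kishi coupling adds the alkenylchromium species to the aldehyde only, keeps the E geometry and tolerates the free hydroxyl, the methylene lactone and the angelate; the new carbinol centre may form as either epimer because it is oxidised next.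

Step 21
Reactants: 29 (3aα-H,8aβ-H)-7α-hydroxy-7β-[(2E)-1-hydroxybut-2-en-1-yl]-6α-methyl-3-methylidene-2-oxo-4β-(triisopropylsilyloxy)octahydro-2H-cyclohepta[b]furan-8β-yl (2Z)-2-methylbut-2-enoate
Product: 30 (3aα-H,8aβ-H)-7β-[(2E)-but-2-enoyl]-7α-hydroxy-6α-methyl-3-methylidene-2-oxo-4β-(triisopropylsilyloxy)octahydro-2H-cyclohepta[b]furan-8β-yl (2Z)-2-methylbut-2-enoate
Conditions: MnO2 (activated, excess), CH2Cl2, rt
Reagents that add atoms: none
Why: Manganese dioxide oxidation is selective for the allylic alcohol and should give the E-enone without touching the tertiary hydroxyl.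

Step 22
Reactants: 30 (3aα-H,8aβ-H)-7β-[(2E)-but-2-enoyl]-7α-hydroxy-6α-methyl-3-methylidene-2-oxo-4β-(triisopropylsilyloxy)octahydro-2H-cyclohepta[b]furan-8β-yl (2Z)-2-methylbut-2-enoate
Product: 31 (3aS,4S,6S,7S,8S,8aR)-7-[(2E)-but-2-enoyl]-4,7-dihydroxy-6-methyl-3-methylidene-2-oxooctahydro-2H-cyclohepta[b]furan-8-yl (2Z)-2-methylbut-2-enoate
Conditions: HF·pyridine, THF, 0 °C → rt
Reagents that add atoms: none
Why: Fluoride-mediated desilylation under weakly acidic conditions should free the 4-hydroxyl without conjugate addition to the enone or methylene lactone and without isomerising the angelate.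

**Compound list**
1 | methyl 2-(furan-2-yl)acetate | COC(=O)Cc1ccco1 | starting material
2 | methyl 2-(5-formylfuran-2-yl)acetate | COC(=O)Cc1ccc(C=O)o1 | intermediate
3 | methyl 2-[5-(dimethoxymethyl)furan-2-yl]acetate | COC(=O)Cc1ccc(C(OC)OC)o1 | intermediate
4 | tetrachlorocyclopropene | ClC1=C(Cl)C1(Cl)Cl | starting material
5 | tetrabromocyclopropene | BrC1=C(Br)C1(Br)Br | intermediate
6 | rac-methyl 2-[2,3,3,4-tetrabromo-5-(dimethoxymethyl)-8-oxatricyclo[3.2.1.0(2,4)]oct-6-en-1-yl]acetate (Diels–Alder adduct; exo/endo not defined, both open to 7) | COC(=O)CC12OC(C(OC)OC)(C=C1)C1(Br)C(Br)(Br)C21Br | intermediate (not isolated)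
7 | rac-methyl 2-[2,2,3,4-tetrabromo-5-(dimethoxymethyl)-8-oxabicyclo[3.2.1]octa-3,6-dien-1-yl]acetate (may contain the allylic isomer with CBr2 at C-4) | COC(=O)C[C@]12O[C@](C(OC)OC)(C=C1)C(Br)=C(Br)C2(Br)Br | intermediate
8 | rac-methyl 2-[3,4-dibromo-5-(dimethoxymethyl)-2-oxo-8-oxabicyclo[3.2.1]octa-3,6-dien-1-yl]acetate | COC(=O)C[C@]12O[C@](C(OC)OC)(C=C1)C(Br)=C(Br)C2=O | intermediate
9 | rac-methyl 2-[3-bromo-5-(dimethoxymethyl)-2-oxo-8-oxabicyclo[3.2.1]octa-3,6-dien-1-yl]acetate | COC(=O)C[C@]12O[C@](C(OC)OC)(C=C1)C=C(Br)C2=O | intermediate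
10 | rac-methyl 2-[3-bromo-5-(dimethoxymethyl)-4-exo-methyl-2-oxo-8-oxabicyclo[3.2.1]oct-6-en-1-yl]acetate (C-3 epimers) | COC(=O)C[C@]12O[C@](C(OC)OC)(C=C1)[C@@H](C)C(Br)C2=O | intermediate (not isolated)
11 | rac-methyl 2-[5-(dimethoxymethyl)-4-exo-methyl-2-oxo-8-oxabicyclo[3.2.1]oct-6-en-1-yl]acetate | COC(=O)C[C@]12O[C@](C(OC)OC)(C=C1)[C@@H](C)CC2=O | intermediate
12 | methyl 2-[(2S)-5-(dimethoxymethyl)-2-endo-hydroxy-4-exo-methyl-8-oxabicyclo[3.2.1]oct-6-en-1-yl]acetate (single enantiomer) | COC(=O)C[C@]12O[C@](C(OC)OC)(C=C1)[C@@H](C)C[C@@H]2O | intermediate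
13 | 2-endo-O-triisopropylsilyl ether of 12 | COC(=O)C[C@]12O[C@](C(OC)OC)(C=C1)[C@@H](C)C[C@@H]2O[Si](C(C)C)(C(C)C)C(C)C | intermediate
14 | 6-exo,7-exo-diol of 13 (diol ester) | COC(=O)C[C@]12O[C@](C(OC)OC)([C@H](O)[C@@H]1O)[C@@H](C)C[C@@H]2O[Si](C(C)C)(C(C)C)C(C)C | intermediate (not isolated)
15 | tricyclic γ-lactone closed on the 7-exo oxygen, 6-exo-OH free | O=C1C[C@]23O[C@](C(OC)OC)([C@H](O)[C@@H]2O1)[C@@H](C)C[C@@H]3O[Si](C(C)C)(C(C)C)C(C)C | intermediate
16 | 6-ketone of 15 | O=C1C[C@]23O[C@](C(OC)OC)(C(=O)[C@@H]2O1)[C@@H](C)C[C@@H]3O[Si](C(C)C)(C(C)C)C(C)C | intermediate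
17 | 6-endo-alcohol (C-6 epimer of 15) | O=C1C[C@]23O[C@](C(OC)OC)([C@@H](O)[C@@H]2O1)[C@@H](C)C[C@@H]3O[Si](C(C)C)(C(C)C)C(C)C | intermediate
18 | 6-endo-O-triethylsilyl ether of 17 | O=C1C[C@]23O[C@](C(OC)OC)([C@@H](O[Si](CC)(CC)CC)[C@@H]2O1)[C@@H](C)C[C@@H]3O[Si](C(C)C)(C(C)C)C(C)C | intermediate
19 | butenolide: 7β-(dimethoxymethyl)-7α-hydroxy-6α-methyl-8β-(triethylsilyloxy)-4β-(triisopropylsilyloxy)-5,6,7,8-tetrahydro-4H-cyclohepta[b]furan-2(8aH)-one | O=C1C=C2[C@@H](O[Si](C(C)C)(C(C)C)C(C)C)C[C@H](C)[C@@](O)(C(OC)OC)[C@@H](O[Si](CC)(CC)CC)[C@@H]2O1 | intermediate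
20 | trans-fused lactone (3aα-H,8aβ-H), otherwise as 19 | O=C1C[C@H]2[C@@H](O[Si](C(C)C)(C(C)C)C(C)C)C[C@H](C)[C@@](O)(C(OC)OC)[C@@H](O[Si](CC)(CC)CC)[C@@H]2O1 | intermediate
21 | 3-[(dimethylamino)methyl] derivative of 20 (Mannich base, C-3 epimers) | O=C1C(CN(C)C)[C@H]2[C@@H](O[Si](C(C)C)(C(C)C)C(C)C)C[C@H](C)[C@@](O)(C(OC)OC)[C@@H](O[Si](CC)(CC)CC)[C@@H]2O1 | intermediate (not isolated)
22 | trimethylammonium iodide of 21 (methiodide) | O=C1C(C[N+](C)(C)C)[C@H]2[C@@H](O[Si](C(C)C)(C(C)C)C(C)C)C[C@H](C)[C@@](O)(C(OC)OC)[C@@H](O[Si](CC)(CC)CC)[C@@H]2O1.[I-] | intermediate (not isolated)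
23 | 3-methylidene lactone with 8β-OTES and 4β-OTIPS | C=C1C(=O)O[C@@H]2[C@@H]1[C@@H](O[Si](C(C)C)(C(C)C)C(C)C)C[C@H](C)[C@@](O)(C(OC)OC)[C@H]2O[Si](CC)(CC)CC | intermediate
24 | 3-methylidene lactone with free 8β-OH | C=C1C(=O)O[C@@H]2[C@@H]1[C@@H](O[Si](C(C)C)(C(C)C)C(C)C)C[C@H](C)[C@@](O)(C(OC)OC)[C@H]2O | intermediate
25 | angelic acid, (2Z)-2-methylbut-2-enoic acid | C/C=C(/C)C(=O)O | starting material
26 | 8β-angelate with 7β-dimethoxymethyl and 4β-OTIPS | C=C1C(=O)O[C@@H]2[C@@H]1[C@@H](O[Si](C(C)C)(C(C)C)C(C)C)C[C@H](C)[C@@](O)(C(OC)OC)[C@H]2OC(=O)/C(C)=C\C | intermediate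
27 | 7β-formyl-7α-hydroxy compound (aldehyde) | C=C1C(=O)O[C@@H]2[C@@H]1[C@@H](O[Si](C(C)C)(C(C)C)C(C)C)C[C@H](C)[C@@](O)(C=O)[C@H]2OC(=O)/C(C)=C\C | intermediate
28 | (E)-1-bromoprop-1-ene | C/C=C/Br | starting material
29 | 7β-[(2E)-1-hydroxybut-2-en-1-yl] compound (both carbinol epimers) | C=C1C(=O)O[C@@H]2[C@@H]1[C@@H](O[Si](C(C)C)(C(C)C)C(C)C)C[C@H](C)[C@@](O)(C(O)/C=C/C)[C@H]2OC(=O)/C(C)=C\C | intermediate
30 | 4-O-triisopropylsilyl ether of the target | C=C1C(=O)O[C@@H]2[C@@H]1[C@@H](O[Si](C(C)C)(C(C)C)C(C)C)C[C@H](C)[C@@](O)(C(=O)/C=C/C)[C@H]2OC(=O)/C(C)=C\C | intermediate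
31 | (3aS,4S,6S,7S,8S,8aR)-7-[(2E)-but-2-enoyl]-4,7-dihydroxy-6-methyl-3-methylidene-2-oxooctahydro-2H-cyclohepta[b]furan-8-yl (2Z)-2-methylbut-2-enoate (CNP0206014.2) | C=C1C(=O)O[C@@H]2[C@@H]1[C@@H](O)C[C@H](C)[C@@](O)(C(=O)/C=C/C)[C@H]2OC(=O)/C(C)=C\C | target

**Step count**
Total: 22 steps. Longest linear sequence: 21 steps (steps 1, 2 and 4–22 from methyl 2-(furan-2-yl)acetate); step 3 is a one-step side branch.

**Steps most likely to fail**

Step 15. What may go wrong: hydrogen is delivered to the convex β-face because the tertiary hydroxyl does not bind the catalyst (poor facial selectivity, which would give the cis-fused lactone), or the ether bridge re-closes by oxa-Michael addition before reduction. Fallback, from 19 back to 20: the hydride is delivered from a silicon tether instead of from a catalyst. 1,1,3,3-Tetramethyldisilazane should convert the tertiary alcohol of 19 into the 7-O-dimethylsilyl ether of 19 F1, which also blocks re-closure. A catalytic amount of fluoride (TBAF, THF, −40 °C) should then trigger intramolecular conjugate hydride transfer from silicon to C-3a on the α-face, where the tether sits. Aqueous work-up should hydrolyse the silyl enolate and the Si–O bond and return 20.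

Step 5. What may go wrong: water attacks the allyl-cation terminus next to the acetal-bearing bridgehead (wrong regiochemistry of carbonyl formation), or the acid set free hydrolyses the acetal. Fallback, from 3 back to 8: the oxygen is delivered intramolecularly. Saponification of 3 (LiOH, THF–H2O) should give 2-[5-(dimethoxymethyl)furan-2-yl]acetic acid F2. Cycloaddition with 5 under the conditions of step 4 should give the tetrabromo acid rac-2-[2,2,3,4-tetrabromo-5-(dimethoxymethyl)-8-oxabicyclo[3.2.1]octa-3,6-dien-1-yl]acetic acid F3. With Ag2CO3 in aqueous acetone the carboxylate should capture the neighbouring cation terminus in a five-membered ring, and the acyloxy bromide so formed should hydrolyse to the γ-keto acid rac-2-[3,4-dibromo-5-(dimethoxymethyl)-2-oxo-8-oxabicyclo[3.2.1]octa-3,6-dien-1-yl]acetic acid F4. Methylation with trimethylsilyldiazomethane returns 8.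

Step 8. What may go wrong: the catalyst does not override the substrate's own facial bias, or the hindered ketone reacts mainly by the uncatalysed pathway (low selectivity in separating the antipodes). Fallback, from 11 back to 12: reduction and resolution are separated. Luche reduction (NaBH4, CeCl3, MeOH, −78 °C) should give the racemic endo-alcohol rac-methyl 2-[5-(dimethoxymethyl)-2-endo-hydroxy-4-exo-methyl-8-oxabicyclo[3.2.1]oct-6-en-1-yl]acetate F5. A lipase-catalysed acylation (Burkholderia cepacia lipase, vinyl acetate, MTBE) should then acetylate the (2R)-antipode, following the usual enantiopreference of lipases for secondary alcohols, to the acetate methyl 2-[(2R)-2-endo-acetoxy-5-(dimethoxymethyl)-4-exo-methyl-8-oxabicyclo[3.2.1]oct-6-en-1-yl]acetate F6. The unreacted (2S)-alcohol is 12.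

**Further compounds**
F1 | step 15 | 7-O-dimethylsilyl ether of 19 | O=C1C=C2[C@@H](O[Si](C(C)C)(C(C)C)C(C)C)C[C@H](C)[C@@](O[SiH](C)C)(C(OC)OC)[C@@H](O[Si](CC)(CC)CC)[C@@H]2O1
F2 | step 5 | 2-[5-(dimethoxymethyl)furan-2-yl]acetic acid | OC(=O)Cc1ccc(C(OC)OC)o1
F3 | step 5 | rac-2-[2,2,3,4-tetrabromo-5-(dimethoxymethyl)-8-oxabicyclo[3.2.1]octa-3,6-dien-1-yl]acetic acid | OC(=O)C[C@]12O[C@](C(OC)OC)(C=C1)C(Br)=C(Br)C2(Br)Br
F4 | step 5 | rac-2-[3,4-dibromo-5-(dimethoxymethyl)-2-oxo-8-oxabicyclo[3.2.1]octa-3,6-dien-1-yl]acetic acid | OC(=O)C[C@]12O[C@](C(OC)OC)(C=C1)C(Br)=C(Br)C2=O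
F5 | step 8 | rac-methyl 2-[5-(dimethoxymethyl)-2-endo-hydroxy-4-exo-methyl-8-oxabicyclo[3.2.1]oct-6-en-1-yl]acetate (racemate, drawn as the enantiomer 12) | COC(=O)C[C@]12O[C@](C(OC)OC)(C=C1)[C@@H](C)C[C@@H]2O
F6 | step 8 | methyl 2-[(2R)-2-endo-acetoxy-5-(dimethoxymethyl)-4-exo-methyl-8-oxabicyclo[3.2.1]oct-6-en-1-yl]acetate (acetate of the antipode of 12) | COC(=O)C[C@@]12O[C@@](C(OC)OC)(C=C1)[C@H](C)C[C@H]2OC(C)=O
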